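**Retrosynthetic overview**
1. The acrylate comes from a C13 terminal alkyne by Markovnikov hydromethoxycarbonylation; the alkyne comes from a C13 aldehyde whose configuration is set by equilibration.
2. Rings C and B close in one SmI2 cascade on a trialdehyde enoate: C9–C11 by ketyl–olefin addition, then C6–C8 by aldol.
3. The enoate side chain comes from Michael addition of a pent-4-enal hydrazone aza-enolate to an α-methylene spirolactone (C13–C14), with selenation; one ozonolysis then unveils all three aldehydes and the C8=C9 bond.
4. The spiro δ-lactone comes from an anti-Markovnikov C20–O bond formation with 6-endo radical annulation between the ring A alkene and 2-(bromomethyl)acrylic acid (key step, sets C10).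
5. Ring A comes from 4,4-dimethylcyclohex-2-enone; ring order is A (bought), lactone, C, B.

Assumption: atom labels C1–C20 follow ent-kaurane numbering of the target (C7 lactone carbonyl, C20 lactone OCH2, C10 spiro carbon, C15–C17 acrylate); racemic compounds are shown by the SMILES of the enantiomer that is carried on.

**Step 1**
Reactants: 1 4,4-dimethylcyclohex-2-en-1-one
Product: 4 rac-3-ethenyl-4,4-dimethyl-2-methylidenecyclohexan-1-one, via Mannich base 2 (not isolated), via ammonium iodide 3 (not isolated)
Conditions: CH2=CHMgBr, CuBr·SMe2 (10 mol %), THF, −40 °C; then CH2=NMe2+ I−, −40 °C → rt; then MeI, CH2Cl2, rt; then NaHCO3 (aq), rt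
Reagents that add atoms: vinylmagnesium bromide C=C[Mg]Br; N,N-dimethylmethyleneiminium iodide C=[N+](C)C.[I-]; iodomethane CI (its methyl is found only in 3 and leaves as trimethylamine)
Why: Copper-catalysed conjugate addition of the vinyl Grignard reagent gives a magnesium enolate that is trapped regiospecifically at C10 by the iminium salt (Mannich reaction), and quaternisation followed by base-induced elimination of trimethylamine installs the exocyclic methylene, the C5 stereocentre being formed racemic at this point.

**Step 2**
Reactants: 4 rac-3-ethenyl-4,4-dimethyl-2-methylidenecyclohexan-1-one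
Product: 5 rac-(1S,3R)-3-ethenyl-4,4-dimethyl-2-methylidenecyclohexan-1-ol (cis)
Conditions: NaBH4, CeCl3·7H2O, MeOH, −78 °C → 0 °C
Reagents that add atoms: none
Why: Luche reduction delivers hydride 1,2 only, and attack on the face opposite the pseudo-axial C5 vinyl group (held axial by allylic strain against the exocyclic methylene) gives the cis-1,3 allylic alcohol.

**Step 3**
Reactants: 5 rac-(1S,3R)-3-ethenyl-4,4-dimethyl-2-methylidenecyclohexan-1-ol
Product: 6 (1S,3R)-3-ethenyl-4,4-dimethyl-2-methylidenecyclohexan-1-ol
Conditions: Burkholderia cepacia lipase, vinyl acetate, t-BuOMe, 30 °C, to 55% conversion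
Reagents that add atoms: none
Why: Lipase-catalysed kinetic resolution by transesterification, in which by Kazlauskas' rule the (1R,3S) enantiomer is acetylated and the (1S,3R) alcohol, which carries the C1 and C5 configurations of the target, is recovered in high ee.

**Step 4**
Reactants: 6 (1S,3R)-3-ethenyl-4,4-dimethyl-2-methylidenecyclohexan-1-ol
Product: 7 (1S,3R)-3-ethenyl-4,4-dimethyl-2-methylidenecyclohexyl acetate
Conditions: Ac2O, pyridine, 4-(dimethylamino)pyridine (cat.), CH2Cl2, 0 °C → rt
Reagents that add atoms: acetic anhydride CC(=O)OC(C)=O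
Why: Nucleophile-catalysed acylation of the secondary allylic alcohol proceeds with retention at C1 and installs the C1 acetate of the target before any other hydroxyl exists.

**Step 5**
Reactants: 8 pent-4-enal
Product: 9 (E)-pent-4-enal N,N-dimethylhydrazone
Conditions: Me2NNH2, MgSO4, CH2Cl2, 0 °C → rt
Reagents that add atoms: 1,1-dimethylhydrazine CN(C)N
Why: Condensation gives the Corey–Enders hydrazone, which serves as a formyl-bearing C13 carbanion equivalent.

**Step 6**
Reactants: 7 (1S,3R)-3-ethenyl-4,4-dimethyl-2-methylidenecyclohexyl acetate; 10 2-(bromomethyl)prop-2-enoic acid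
Product: 11 (6S,7S,11R)-11-ethenyl-10,10-dimethyl-4-methylidene-3-oxo-2-oxaspiro[5.5]undecan-7-yl acetate
Conditions: 9-mesityl-3,6-di-tert-butyl-10-phenylacridinium tetrafluoroborate (5 mol %), NaHCO3, ClCH2CH2Cl, 450 nm LEDs, rt, 10 added over 8 h
Reagents that add atoms: none
Why: Proposed new method: the excited acridinium oxidises the carboxylate of 10 to an acyloxy radical (or the alkene to a radical cation that the carboxylate traps), either way forming the C20–O bond at the CH2 terminus (anti-Markovnikov) and a tertiary C10 radical, which closes 6-endo-trig onto the acrylate CH2 (C9) from the face anti to the cis OAc and vinyl groups and away from the axial C4 methyl (setting C10), after which the β-bromo ester radical expels a bromine atom that is reduced by the acridine radical; the closest known reaction is the acridinium-photocatalysed polar radical crossover cycloaddition of alkenes with unsaturated acids to γ-butyrolactones, here extended to a 1,1-disubstituted alkene, a 6-endo ring closure and an addition–fragmentation ending.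

**Step 7**
Reactants: 11 (6S,7S,11R)-11-ethenyl-10,10-dimethyl-4-methylidene-3-oxo-2-oxaspiro[5.5]undecan-7-yl acetate; 9 (E)-pent-4-enal N,N-dimethylhydrazone
Product: 14 C8-phenylselanyl spirolactone bearing the 2-[(dimethylhydrazinylidene)methyl]pent-4-enyl chain at C8 (C8 and C13 epimers), via lithium aza-enolate 12 (not isolated), via lithium lactone enolate 13 (not isolated)
Conditions: 9, LiN(i-Pr)2, THF, 0 °C; then 11, −78 °C; then PhSeBr, −78 °C
Reagents that add atoms: phenylselenyl bromide Br[Se]c1ccccc1; lithium diisopropylamide CC(C)N([Li])C(C)C (its lithium is found only in 12 and 13)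
Why: Aza-enolate Michael addition (Enders-type hydrazone conjugate addition) to the unhindered exocyclic methylene forms the C13–C14 bond and the resulting lactone enolate is selenenylated at C8, both new centres being formed as mixtures because C8 is removed in step 8 and C13 is corrected in step 9.

**Step 8**
Reactants: 14 C8-phenylselanyl spirolactone hydrazone
Product: 16 trialdehyde enoate (C6, C11 and C16 aldehydes; C8=C9 lactone; C13 epimers), via selenoxide trialdehyde 15 (not isolated)
Conditions: O3, pyridine, CH2Cl2, −78 °C; N2 purge, then → rt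
Reagents that add atoms: ozone [O-][O+]=O
Why: Ozonolysis cleaves the two terminal alkenes and the hydrazone C=N to the three aldehydes and oxidises the selenide to the selenoxide, whose syn-elimination on warming gives the endocyclic C8=C9 enoate (the exocyclic alkylidene alternative suffers allylic 1,3-strain), so the enoate appears only after the ozone has gone.

**Step 9**
Reactants: 16 trialdehyde enoate
Product: 18 tetracyclic C13 aldehyde (target skeleton with CHO at C13), via C13-epimeric aldehyde 17 (not isolated)
Conditions: SmI2 (2.2 equiv, added slowly), LiBr, t-BuOH, THF, −78 °C; then 1,8-diazabicyclo[5.4.0]undec-7-ene (cat.), CH2Cl2, rt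
Reagents that add atoms: none
Why: SmI2 ketyl–olefin cyclisation/aldol cascade, in which the C11 ketyl adds 6-endo to C9 of the enoate through a chair with the samarium alkoxide equatorial and on the face away from C5 (setting C9 and C11), the second electron gives the C8 samarium enolate that closes ring B on the C6 aldehyde (C8 fixed by the tether, C6 hydroxyl on the face away from the lactone bridge and the C4 methyls), and the base then moves the C13 formyl group of 17 to the equatorial position because the axial epimer is syn-axial to C7.

**Step 10**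
Reactants: 18 tetracyclic C13 aldehyde
Product: 19 tetracyclic C13 alkyne (ethynyl at C13)
Conditions: (MeO)2P(O)CHN2, KOt-Bu, THF, −78 °C → rt
Reagents that add atoms: dimethyl (diazomethyl)phosphonate COP(=O)(OC)C=[N+]=[N-]
Why: Seyferth–Gilbert homologation turns the aldehyde into the terminal alkyne at low temperature without methanolysis of the acetate, and any base-induced epimerisation at C13 only returns the favoured equatorial isomer.

**Step 11**
Reactants: 19 tetracyclic C13 alkyne
Product: 20 target CNP0421185.1
Conditions: Pd(OAc)2 (2 mol %), 2-(diphenylphosphino)pyridine, CH3SO3H, CO (20 bar), MeOH, 50 °C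
Reagents that add atoms: carbon monoxide [C-]#[O+]; methanol CO
Why: Palladium-catalysed Markovnikov hydromethoxycarbonylation of the terminal alkyne (2-pyridylphosphine/acid system) places CO2Me on the internal carbon and gives the 2-substituted acrylate directly with no change at any stereocentre.

**Compound list**
1 | 4,4-dimethylcyclohex-2-en-1-one | O=C1C=CC(C)(C)CC1 | starting material
2 | Mannich base: trans-2-[(dimethylamino)methyl]-3-ethenyl-4,4-dimethylcyclohexan-1-one (racemic) | CN(C)C[C@@H]1C(=O)CCC(C)(C)[C@H]1C=C | intermediate
3 | ammonium iodide: [(2-ethenyl-3,3-dimethyl-6-oxocyclohexyl)methyl]trimethylazanium iodide (trans, racemic) | C[N+](C)(C)C[C@@H]1C(=O)CCC(C)(C)[C@H]1C=C.[I-] | intermediate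
4 | rac-3-ethenyl-4,4-dimethyl-2-methylidenecyclohexan-1-one | C=C1C(=O)CCC(C)(C)[C@H]1C=C | intermediate
5 | rac-(1S,3R)-3-ethenyl-4,4-dimethyl-2-methylidenecyclohexan-1-ol (cis, racemic) | C=C1[C@@H](O)CCC(C)(C)[C@H]1C=C | intermediate
6 | (1S,3R)-3-ethenyl-4,4-dimethyl-2-methylidenecyclohexan-1-ol | C=C1[C@@H](O)CCC(C)(C)[C@H]1C=C | intermediate
7 | (1S,3R)-3-ethenyl-4,4-dimethyl-2-methylidenecyclohexyl acetate | C=C1[C@@H](OC(C)=O)CCC(C)(C)[C@H]1C=C | intermediate
8 | pent-4-enal | C=CCCC=O | starting material
9 | (E)-pent-4-enal N,N-dimethylhydrazone | C=CCC/C=N/N(C)C | intermediate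
10 | 2-(bromomethyl)prop-2-enoic acid | C=C(CBr)C(=O)O | starting material
11 | (6S,7S,11R)-11-ethenyl-10,10-dimethyl-4-methylidene-3-oxo-2-oxaspiro[5.5]undecan-7-yl acetate (C20–O, OAc and vinyl on one face of ring A, C9 on the other) | C=C1C(=O)OC[C@@]2(C1)[C@@H](OC(C)=O)CCC(C)(C)[C@H]2C=C | intermediate
12 | lithium aza-enolate of 9 | C=CC/C=C/N([Li])N(C)C | intermediate
13 | lithium lactone enolate from Michael addition of 12 to 11 (C13 epimers) | C=CCC(/C=N/N(C)C)CC1=C(O[Li])OC[C@@]2(C1)[C@@H](OC(C)=O)CCC(C)(C)[C@H]2C=C | intermediate
14 | spirolactone 11 skeleton with PhSe and the CH2–CH(CH=N–NMe2)(CH2CH=CH2) chain on C8 (C8 and C13 epimers) | C=CCC(/C=N/N(C)C)CC1([Se]c3ccccc3)C(=O)OC[C@@]2(C1)[C@@H](OC(C)=O)CCC(C)(C)[C@H]2C=C | intermediate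
15 | selenoxide trialdehyde (C6, C11, C16 aldehydes; PhSe(O) on C8; C8 and C13 epimers) | O=CCC(C=O)CC1([Se](=O)c3ccccc3)C(=O)OC[C@@]2(C1)[C@@H](OC(C)=O)CCC(C)(C)[C@H]2C=O | intermediate
16 | trialdehyde enoate: 11-formyl-4-(2-formyl-4-oxobutyl)-10,10-dimethyl-3-oxo-2-oxaspiro[5.5]undec-4-en-7-yl acetate, ring stereocentres as in 11 (C13 epimers) | O=CCC(C=O)CC1=C[C@]2(COC1=O)[C@@H](OC(C)=O)CCC(C)(C)[C@H]2C=O | intermediate
17 | C13-epimeric tetracyclic aldehyde (axial CHO at C13) | O=C[C@H]1C[C@H](O)[C@@H]2[C@]3(C1)C(=O)OC[C@]21[C@@H](OC(C)=O)CCC(C)(C)[C@H]1[C@@H]3O | intermediate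
18 | tetracyclic C13 aldehyde (target with CHO in place of the acrylate; all ring stereocentres as in the target) | O=C[C@@H]1C[C@H](O)[C@@H]2[C@]3(C1)C(=O)OC[C@]21[C@@H](OC(C)=O)CCC(C)(C)[C@H]1[C@@H]3O | intermediate
19 | tetracyclic C13 alkyne (target with ethynyl in place of the acrylate) | C#C[C@@H]1C[C@H](O)[C@@H]2[C@]3(C1)C(=O)OC[C@]21[C@@H](OC(C)=O)CCC(C)(C)[C@H]1[C@@H]3O | intermediate
20 | CNP0421185.1: methyl 2-substituted acrylate of the 1-acetoxy-6,11-dihydroxy 7,20-lactone tetracycle | C=C(C(=O)OC)[C@@H]1C[C@H](O)[C@@H]2[C@]3(C1)C(=O)OC[C@]21[C@@H](OC(C)=O)CCC(C)(C)[C@H]1[C@@H]3O | target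

**Totals**
Total step count: 11. Longest linear sequence: 10 (steps 1–4 and 6–11).

**Three steps most likely to fail**

Step 6 (the proposed new annulation). Risks are slow 6-endo closure through the ester, intermolecular capture of the C10 radical by a second molecule of 10, and attack of the acyloxy radical on the vinyl group or the doubly allylic C5–H. The fallback uses known chemistry, sets out from 7 and comes back at 11. The 1,1-disubstituted alkene of 7 is epoxidised selectively with m-CPBA (NaHCO3, CH2Cl2, 0 °C) to the spiro-epoxide F1. Titanocene chloride, (C5H5)2TiCl with trivalent titanium, made from (C5H5)2TiCl2 and Zn in THF with 2,4,6-collidine hydrochloride, opens F1 reductively to the same tertiary C10 radical with oxygen already on C20; this radical adds to 2,2,2-trifluoroethyl acrylate and the titanium alkoxide lactonises to the saturated spirolactone F2. LiN(SiMe3)2 and then CH2=NMe2+ I− give the Mannich base F3, and MeI followed by NaHCO3 eliminates trimethylamine to return 11.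

Step 8 (four oxidative events and one elimination in one flask). Risks are over-oxidation and the regiochemistry of the selenoxide elimination. The fallback sets out from 14 and comes back at 16, separating the events and replacing ozone. The hydrazone is hydrolysed with aqueous CuCl2 (THF, pH 7 buffer) to the aldehyde selenide F4. H2O2 and pyridine (CH2Cl2, 0 °C) then effect selenoxide elimination to the enoate aldehyde F5 with both terminal alkenes intact. Lemieux–Johnson cleavage (OsO4 cat., NaIO4, 2,6-lutidine, dioxane–H2O) cuts only the two electron-rich terminal alkenes and gives 16.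

Step 9 (cascade in the presence of a third aldehyde). Risks are reduction of the spectator C16 aldehyde and pinacol coupling between the C11 and C16 aldehydes; the fallback below answers only the first, and a pinacol-dominated outcome would require masking C16 before the cascade. The fallback sets out from 16 and comes back at 18, replacing chemoselective reduction by exhaustive reduction and selective re-oxidation. Excess SmI2 (6 equiv, LiBr, t-BuOH, THF, then MeOH) runs the cyclisation/aldol and also reduces the spectator aldehyde, giving the tetracyclic triol F6. Only the primary alcohol is then oxidised (2,2,6,6-tetramethylpiperidin-1-oxyl cat., PhI(OAc)2, CH2Cl2), and 1,8-diazabicyclo[5.4.0]undec-7-ene equilibrates C13 to give 18.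

**Further compounds**
F1 | step 6 | spiro-epoxide of 7: (4S,8R)-8-ethenyl-7,7-dimethyl-1-oxaspiro[2.5]octan-4-yl acetate, epoxide oxygen trans to OAc and vinyl | C1O[C@@]12[C@@H](OC(C)=O)CCC(C)(C)[C@H]2C=C
F2 | step 6 | saturated spirolactone: 11-ethenyl-10,10-dimethyl-3-oxo-2-oxaspiro[5.5]undecan-7-yl acetate, stereocentres as in 11 | C1C(=O)OC[C@@]2(C1)[C@@H](OC(C)=O)CCC(C)(C)[C@H]2C=C
F3 | step 6 | Mannich base: F2 with CH2NMe2 on C8 (C8 epimers) | CN(C)CC1C(=O)OC[C@@]2(C1)[C@@H](OC(C)=O)CCC(C)(C)[C@H]2C=C
F4 | step 8 | aldehyde selenide: 14 with CHO in place of the hydrazone (C8 and C13 epimers) | C=CCC(C=O)CC1([Se]c3ccccc3)C(=O)OC[C@@]2(C1)[C@@H](OC(C)=O)CCC(C)(C)[C@H]2C=C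
F5 | step 8 | enoate aldehyde: C8=C9 lactone with the CH2–CH(CHO)(CH2CH=CH2) chain on C8 and vinyl on C5 (C13 epimers) | C=CCC(C=O)CC1=C[C@]2(COC1=O)[C@@H](OC(C)=O)CCC(C)(C)[C@H]2C=C
F6 | step 9 | tetracyclic triol: 18 with CH2OH in place of CHO at C13 (C13 epimers) | OCC1C[C@H](O)[C@@H]2[C@]3(C1)C(=O)OC[C@]21[C@@H](OC(C)=O)CCC(C)(C)[C@H]1[C@@H]3O
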